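**Retrosynthetic overview**
- Feature: O1 of ring C is bonded to C8a of ring A. C8a is ortho to the C4 acyl carbon and para to the C6 methoxy group, so it is where the radical cation of a 2,3,4-trimethoxybenzoyl ring should accept an oxygen nucleophile in a six-membered closure.
- The target comes from 5,6,7,2',3'-pentamethoxy-5'-pivaloyloxyflavone by chelation-directed cleavage of the 5-methyl ether and methanolysis of the pivalate.
- That flavone comes from 1-(2,3-dimethoxy-5-pivaloyloxyphenyl)-3-(2,3,4-trimethoxyphenyl)propane-1,3-dione by anodic C–H/O–H coupling (O1–C8a). Ring C is the only ring formed; rings A and B are bought.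
- The diketone comes from C-acylation (C2–C3 bond) of the lithium enolate of 2',3',4'-trimethoxyacetophenone with 2,3-dimethoxy-5-(pivaloyloxy)benzoyl chloride, itself made from 5-bromo-2,3-dimethoxybenzoic acid by hydroxylation, pivaloylation and chlorination.

Key step: step 5

Assumption: 5-bromo-2,3-dimethoxybenzoic acid is taken as a purchasable compound, and the 1,3-diketone, drawn in its diketo form, is taken to react through its enol.

**Step 1**
Reactants: 1 5-bromo-2,3-dimethoxybenzoic acid
Product: 2 5-hydroxy-2,3-dimethoxybenzoic acid
Conditions: Cu(acac)2 (5 mol %), N,N'-bis(4-hydroxy-2,6-dimethylphenyl)oxalamide (5 mol %), LiOH·H2O (4 equiv), DMSO/H2O 4:1, 80 °C, Ar; then 1 M HCl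
Reagents that add atoms: lithium hydroxide, [Li+].[OH-]
Why: Ullmann-type copper-catalysed hydroxylation of an aryl bromide with hydroxide under oxalamide ligation should replace C5–Br by C5–OH, the acid being carried as its inert lithium carboxylate and the methyl ethers being untouched.

**Step 2**
Reactants: 2 5-hydroxy-2,3-dimethoxybenzoic acid; 3 pivaloyl chloride
Product: 4 2,3-dimethoxy-5-(pivaloyloxy)benzoic acid
Conditions: NaOH (2.2 equiv), H2O/THF, 0 °C, N2, PivCl (1.15 equiv); then 1 M HCl to pH 2
Reagents that add atoms: pivaloyl chloride, CC(C)(C)C(=O)Cl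
Why: Schotten–Baumann O-acylation, in which the phenoxide of the dianion is far more nucleophilic than the carboxylate, so the aryl pivalate should form and any mixed anhydride is hydrolysed back to the acid before acidification.

**Step 3**
Reactants: 4 2,3-dimethoxy-5-(pivaloyloxy)benzoic acid
Product: 5 2,3-dimethoxy-5-(pivaloyloxy)benzoyl chloride
Conditions: (COCl)2 (1.5 equiv), DMF (cat.), CH2Cl2, 0 °C → rt; evaporate, use crude
Reagents that add atoms: oxalyl chloride, O=C(Cl)C(=O)Cl
Why: Standard acid chloride formation through the Vilsmeier chloroiminium species from DMF and oxalyl chloride; the aryl pivalate and the methyl ethers are inert and only gases are lost.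

**Step 4**
Reactants: 6 2',3',4'-trimethoxyacetophenone; 5 2,3-dimethoxy-5-(pivaloyloxy)benzoyl chloride
Product: 8 1-(2,3-dimethoxy-5-pivaloyloxyphenyl)-3-(2,3,4-trimethoxyphenyl)propane-1,3-dione, via lithium enolate 7 (not isolated)
Conditions: 6 (2.0 equiv), LiN(SiMe3)2 (2.05 equiv), THF, −78 °C, 45 min; then 5 (1.0 equiv) in THF, −78 → 0 °C; 1 M HCl; excess 6 recovered
Reagents that add atoms: none
Why: Crossed Claisen-type C-acylation of a preformed lithium enolate by an aroyl chloride at −78 °C, in which the second equivalent of enolate takes up the acidic proton of the 1,3-diketone so that bis-acylation is suppressed, while the hindered aryl pivalate is far less electrophilic than the acid chloride and should survive.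

**Step 5**
Reactants: 8 1-(2,3-dimethoxy-5-pivaloyloxyphenyl)-3-(2,3,4-trimethoxyphenyl)propane-1,3-dione
Product: 9 5,6,7,2',3'-pentamethoxy-5'-pivaloyloxyflavone
Conditions: undivided cell, graphite anode, Pt cathode, n-Bu4NPF6 (0.1 M), (CF3)2CHOH, 8 at 0.02 M, constant current 4 mA cm−2 with the anode potential kept at the first oxidation wave of 8, 2.2 F mol−1, 20 °C, Ar
Reagents that add atoms: none
Why: Proposed new method: the 2,3,4-trimethoxybenzoyl ring (ring A) is the most electron-rich π system of 8 and should give up one electron at the carbon anode, with hexafluoroisopropanol stabilising the radical cation; the oxygen on C2 of the Z-enol, brought over C8a by rotation about the C3–C4 bond, then adds to C8a, and loss of a second electron and of the C8a proton restores the aromaticity of ring A while the cathode turns the released protons into H2. The closest known reaction types are the anodic dehydrogenative lactonisation of biaryl-2-carboxylic acids to benzocoumarins and the anodic cyclisation of anilides to benzoxazoles in hexafluoroisopropanol; the enol oxygen of a 1,3-diketone has not been used as the nucleophile in such a C–H/O–H coupling. Ring C closes in a six-membered mode through O1, C2, C3, C4, C4a and C8a (6-exo with respect to the C8–C8a π bond of the radical cation), and C3 cannot compete because its bonding to an ortho carbon of either ring would give a four-membered ring. No stereocentre is formed. The step needs ring selectivity (the C2 oxygen onto C8a of ring A, not the C4 oxygen onto C6' of ring B) and site selectivity (C8a–H, not ipso attack at the methoxy-bearing C5); the first should follow from three methoxy donors on ring A against two methoxy groups and an acyloxy group on ring B, which places the first oxidation on ring A, and the second from the fact that only the C–H position can lose a proton and rearomatise, ipso addition being reversible. The charge is limited to about 2.2 F per mole so that the tetraoxygenated ring A of the product, whose carbonyl is hydrogen-bonded by the solvent, is spared further oxidation.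

**Step 6**
Reactants: 9 5,6,7,2',3'-pentamethoxy-5'-pivaloyloxyflavone
Product: 11 5-hydroxy-6,7,2',3'-tetramethoxy-5'-pivaloyloxyflavone, via dichloroboron chelate 10 (not isolated)
Conditions: BCl3 (1.5 equiv, 1 M in CH2Cl2), CH2Cl2, −78 → 0 °C; then H2O, 0 °C → rt
Reagents that add atoms: none
Why: Chelation-controlled Lewis acid ether cleavage, in which boron binds the C4 carbonyl and the peri 5-methoxy oxygen and chloride removes that methyl group by SN2 to give the six-membered chelate, while the non-chelating methyl ethers at C6, C7, C2' and C3' and the pivalate should stay intact at 0 °C or below.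

**Step 7**
Reactants: 11 5-hydroxy-6,7,2',3'-tetramethoxy-5'-pivaloyloxyflavone
Product: 12 5,5'-dihydroxy-6,7,2',3'-tetramethoxyflavone (CNP0303773.0)
Conditions: K2CO3 (3 equiv), MeOH/THF 3:1, rt → 40 °C, Ar; then 1 M HCl
Reagents that add atoms: none
Why: Base-mediated transesterification (methanolysis) of the aryl pivalate, driven by the good aryloxide leaving group, while the 5-OH is held as its chelated phenoxide, which lowers the electrophilicity of the pyrone ring toward methoxide.

**Compound list**
1 | 5-bromo-2,3-dimethoxybenzoic acid | COc1cc(Br)cc(C(=O)O)c1OC | starting material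
2 | 5-hydroxy-2,3-dimethoxybenzoic acid | COc1cc(O)cc(C(=O)O)c1OC | intermediate
3 | pivaloyl chloride | CC(C)(C)C(=O)Cl | starting material
4 | 2,3-dimethoxy-5-(pivaloyloxy)benzoic acid | COc1cc(OC(=O)C(C)(C)C)cc(C(=O)O)c1OC | intermediate
5 | 2,3-dimethoxy-5-(pivaloyloxy)benzoyl chloride | COc1cc(OC(=O)C(C)(C)C)cc(C(=O)Cl)c1OC | intermediate
6 | 2',3',4'-trimethoxyacetophenone | CC(=O)c1ccc(OC)c(OC)c1OC | starting material
7 | lithium enolate of 2',3',4'-trimethoxyacetophenone | [Li]OC(=C)c1ccc(OC)c(OC)c1OC | intermediate
8 | 1-(2,3-dimethoxy-5-pivaloyloxyphenyl)-3-(2,3,4-trimethoxyphenyl)propane-1,3-dione | COc1cc(OC(=O)C(C)(C)C)cc(C(=O)CC(=O)c2ccc(OC)c(OC)c2OC)c1OC | intermediate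
9 | 5,6,7,2',3'-pentamethoxy-5'-pivaloyloxyflavone | COc1cc(OC(=O)C(C)(C)C)cc(-c2cc(=O)c3c(OC)c(OC)c(OC)cc3o2)c1OC | intermediate
10 | 5-(dichloroboryloxy)-6,7,2',3'-tetramethoxy-5'-pivaloyloxyflavone (boron chelated to the C4 carbonyl) | COc1cc(OC(=O)C(C)(C)C)cc(-c2cc(=O)c3c(OB(Cl)Cl)c(OC)c(OC)cc3o2)c1OC | intermediate
11 | 5-hydroxy-6,7,2',3'-tetramethoxy-5'-pivaloyloxyflavone | COc1cc(OC(=O)C(C)(C)C)cc(-c2cc(=O)c3c(O)c(OC)c(OC)cc3o2)c1OC | intermediate
12 | 5,5'-dihydroxy-6,7,2',3'-tetramethoxyflavone | COc1cc(O)cc(-c2cc(=O)c3c(O)c(OC)c(OC)cc3o2)c1OC | target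

**Step count**
Total steps: 7. Longest linear sequence: 7 steps (1 → 12); ketone 6 enters at step 4.

**Steps most likely to fail**

1. Step 5 (proposed new method). What may go wrong: oxidation of ring B in place of ring A with closure of the other oxygen onto C6', coupling of two radical cations instead of cyclisation, or further oxidation of the product once formed. Fallback by known chemistry, closing ring C through the O1–C2 bond instead: setting out from acid chloride 5, the dilithium dianion of commercial 6'-hydroxy-2',3',4'-trimethoxyacetophenone F1 (LiN(SiMe3)2, 3.2 equiv, THF, −78 → −10 °C) would be C-acylated to 1-(6-hydroxy-2,3,4-trimethoxyphenyl)-3-(2,3-dimethoxy-5-pivaloyloxyphenyl)propane-1,3-dione F2. Acid-catalysed cyclodehydration (H2SO4 cat., AcOH, 60 °C) would then give flavone 9, where the route is rejoined.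

2. Step 4. What may go wrong: O-acylation of the enolate, a second acylation at C3, or acyl transfer from the pivalate to the hard lithium enolate. Fallback by an aldol/oxidation sequence: setting out from acid chloride 5, reduction with LiAlH(O-t-Bu)3 (THF, −78 °C) would give 2,3-dimethoxy-5-(pivaloyloxy)benzaldehyde F3. Aldol addition of lithium enolate 7 (THF, −78 °C) would give racemic 3-(2,3-dimethoxy-5-pivaloyloxyphenyl)-3-hydroxy-1-(2,3,4-trimethoxyphenyl)propan-1-one F4, whose stereocentre is of no consequence. Oxidation of the secondary alcohol with 2-iodoxybenzoic acid (EtOAc, 75 °C) would return diketone 8.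

3. Step 1. What may go wrong: slow oxidative addition to the electron-rich bromide with competing protodebromination, or air oxidation of the electron-rich phenolate under hot basic conditions. Fallback by borylation/oxidation: setting out from bromo acid 1, Fischer esterification (MeOH, H2SO4 cat., reflux) would give methyl 5-bromo-2,3-dimethoxybenzoate F5. Miyaura borylation (B2pin2, Pd(dppf)Cl2, KOAc, dioxane, 90 °C) would give methyl 2,3-dimethoxy-5-(4,4,5,5-tetramethyl-1,3,2-dioxaborolan-2-yl)benzoate F6. Oxidation of the C–B bond (H2O2, NaOH aq, THF, 0 °C) would give methyl 5-hydroxy-2,3-dimethoxybenzoate F7, and saponification in the same pot (NaOH aq, 40 °C, Ar; then HCl) would return hydroxy acid 2.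

**Further compounds**
F1 | step 5 | 6'-hydroxy-2',3',4'-trimethoxyacetophenone (purchased) | CC(=O)c1c(O)cc(OC)c(OC)c1OC
F2 | step 5 | 1-(6-hydroxy-2,3,4-trimethoxyphenyl)-3-(2,3-dimethoxy-5-pivaloyloxyphenyl)propane-1,3-dione | COc1cc(OC(=O)C(C)(C)C)cc(C(=O)CC(=O)c2c(O)cc(OC)c(OC)c2OC)c1OC
F3 | step 4 | 2,3-dimethoxy-5-(pivaloyloxy)benzaldehyde | COc1cc(OC(=O)C(C)(C)C)cc(C=O)c1OC
F4 | step 4 | 3-(2,3-dimethoxy-5-pivaloyloxyphenyl)-3-hydroxy-1-(2,3,4-trimethoxyphenyl)propan-1-one (racemic) | COc1cc(OC(=O)C(C)(C)C)cc(C(O)CC(=O)c2ccc(OC)c(OC)c2OC)c1OC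
F5 | step 1 | methyl 5-bromo-2,3-dimethoxybenzoate | COC(=O)c1cc(Br)cc(OC)c1OC
F6 | step 1 | methyl 2,3-dimethoxy-5-(4,4,5,5-tetramethyl-1,3,2-dioxaborolan-2-yl)benzoate | COC(=O)c1cc(B2OC(C)(C)C(C)(C)O2)cc(OC)c1OC
F7 | step 1 | methyl 5-hydroxy-2,3-dimethoxybenzoate | COC(=O)c1cc(O)cc(OC)c1OC
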